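**Retrosynthetic overview**

1. The route rests on the 2-pyrone ring (O1', C2'(=O), C3', C4', C5', C6'), which hangs by C4' on the C3 methylene of the trans-(3R,4R)-butyrolactone (O1, C2–C5) and carries the carboxyl on C6'. The carboxyl is traced back to an aldehyde and then to a diethyl acetal.
2. The pyrone is cut at C4'–C5' and C6'–O1'. This leaves a (Z)-3-iodobut-2-enoic acid on the lactone (C2', C3', C4') and 3,3-diethoxyprop-1-yne (C5', C6', acetal carbon), joined by palladium-catalysed alkynylation and ZnBr2-directed 6-endo-dig lactonisation.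
3. The iodo acid comes from the C3-propargyl lactone by CO2 carboxylation of the alkyne and anti hydroiodination; the propargyl group enters trans to the C4 arylmethyl group.
4. The C4 stereocentre is set by Evans alkylation of a 3-(3,4-dimethoxyphenyl)propanoyl imide with tert-butyl bromoacetate, followed by reduction and lactonisation.
5. Ring order: butyrolactone first (step 4), pyrone second (step 8); the arene is bought.

Key step: step 8

Remark: the target is read as the trans (3R,4R) lactone with the carboxyl on the pyrone carbon next to the ring oxygen; the (S)-oxazolidinone is the auxiliary enantiomer that leads to this series.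

**Route**

Step 1
Reactants: 1 3-(3,4-dimethoxyphenyl)propanoic acid; 2 (S)-4-benzyloxazolidin-2-one
Product: 4 (4S)-4-benzyl-3-[3-(3,4-dimethoxyphenyl)propanoyl]oxazolidin-2-one, via mixed pivalic anhydride 3 (not isolated)
Conditions: t-BuCOCl, Et3N, THF, −20 °C; then LiCl, 2, −20 °C → rt
Reagents that add atoms: none
Why: N-acylation of the oxazolidinone through the mixed pivalic anhydride with LiCl activation is the standard entry to Evans imides; the hindered pivaloyl carbonyl directs attack to the arylpropanoyl carbonyl, and no stereocentre is touched.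

Step 2
Reactants: 4 (4S)-4-benzyl-3-[3-(3,4-dimethoxyphenyl)propanoyl]oxazolidin-2-one; 5 tert-butyl bromoacetate
Product: 7 tert-butyl (3R)-3-{[(4S)-4-benzyl-2-oxooxazolidin-3-yl]carbonyl}-4-(3,4-dimethoxyphenyl)butanoate, via sodium enolate 6 (not isolated)
Conditions: NaN(SiMe3)2, THF, −78 °C; then 5, −78 → −40 °C
Reagents that add atoms: none
Why: Evans alkylation, in which the chelated (Z)-sodium enolate is alkylated on the face away from the benzyl group of the (S)-auxiliary, so that the new centre (the future lactone C4) should be R.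

Step 3
Reactants: 7 tert-butyl (3R)-3-{[(4S)-4-benzyl-2-oxooxazolidin-3-yl]carbonyl}-4-(3,4-dimethoxyphenyl)butanoate
Product: 8 tert-butyl (3R)-4-(3,4-dimethoxyphenyl)-3-(hydroxymethyl)butanoate
Conditions: LiBH4, MeOH (1.5 equiv), THF, 0 °C
Reagents that add atoms: none
Why: Reductive cleavage of the imide, in which LiBH4 reduces the activated exocyclic imide carbonyl to the primary alcohol and releases the auxiliary while the tert-butyl ester survives and the stereocentre is not enolised.

Step 4
Reactants: 8 tert-butyl (3R)-4-(3,4-dimethoxyphenyl)-3-(hydroxymethyl)butanoate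
Product: 9 (R)-4-(3,4-dimethoxybenzyl)dihydrofuran-2(3H)-one
Conditions: p-TsOH·H2O (10 mol%), toluene, 80 °C
Reagents that add atoms: none
Why: Acid-catalysed lactonisation of the γ-hydroxy tert-butyl ester (5-exo-trig acyl substitution, the tert-butyl group leaving as 2-methylpropene) closes the butyrolactone without touching C4.

Step 5
Reactants: 9 (R)-4-(3,4-dimethoxybenzyl)dihydrofuran-2(3H)-one; 10 propargyl bromide
Product: 12 (3R,4R)-4-(3,4-dimethoxybenzyl)-3-(prop-2-yn-1-yl)dihydrofuran-2(3H)-one, via lithium enolate 11 (not isolated)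
Conditions: LiN(SiMe3)2 (1.05 equiv), THF, −78 °C; then 10, DMPU, −78 → −30 °C
Reagents that add atoms: none
Why: Enolate alkylation (SN2) of the lactone, in which the C4 arylmethyl group shields one face of the planar lithium enolate so that the propargyl group should enter trans and set C3 as R.

Step 6
Reactants: 12 (3R,4R)-4-(3,4-dimethoxybenzyl)-3-(prop-2-yn-1-yl)dihydrofuran-2(3H)-one; 13 carbon dioxide
Product: 14 4-[(3R,4R)-4-(3,4-dimethoxybenzyl)-2-oxotetrahydrofuran-3-yl]but-2-ynoic acid
Conditions: AgI (2 mol%), Cs2CO3 (1.5 equiv), CO2 (2 atm), DMF, 50 °C; then cold 1 M HCl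
Reagents that add atoms: none
Why: Silver-catalysed C–H carboxylation of a terminal alkyne, in which the silver acetylide formed with Cs2CO3 inserts CO2 to give the cesium alk-2-ynoate; carbonate is too weak a base to enolise the lactone, so C3 should stay trans.

Step 7
Reactants: 14 4-[(3R,4R)-4-(3,4-dimethoxybenzyl)-2-oxotetrahydrofuran-3-yl]but-2-ynoic acid
Product: 15 (2Z)-4-[(3R,4R)-4-(3,4-dimethoxybenzyl)-2-oxotetrahydrofuran-3-yl]-3-iodobut-2-enoic acid
Conditions: NaI (3 equiv), AcOH, 90 °C
Reagents that add atoms: sodium iodide, [Na+].[I-]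
Why: Conjugate hydroiodination of an alk-2-ynoic acid, in which iodide adds to the β-carbon and protonation occurs anti, placing iodine cis to the carboxyl (Z), the geometry the ring closure needs.

Step 8
Reactants: 15 (2Z)-4-[(3R,4R)-4-(3,4-dimethoxybenzyl)-2-oxotetrahydrofuran-3-yl]-3-iodobut-2-enoic acid; 16 3,3-diethoxyprop-1-yne
Product: 20 (3R,4R)-3-{[6-(diethoxymethyl)-2-oxo-2H-pyran-4-yl]methyl}-4-(3,4-dimethoxybenzyl)dihydrofuran-2(3H)-one, via lithium acetylide 17 (not isolated), via alkynylzinc bromide 18 (not isolated), via enynoic acid 19 (not isolated)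
Conditions: 16 (2.4 equiv), n-BuLi, THF, −78 °C; ZnBr2 (2.6 equiv), −78 → 0 °C; then 15, Pd(PPh3)4 (5 mol%), THF, 0 °C → rt; aq. NH4Cl, silica plug; then ZnBr2 (20 mol%), THF, rt → 40 °C
Reagents that add atoms: none
Why: Zerovalent palladium inserts into the vinyl C–I bond of 15 with retention of geometry, zinc acetylide 18 transmetalates and reductive elimination forms C4'–C5', giving (Z)-enynoic acid 19 with the carboxyl cis to the alkyne; this is a Negishi-type alkynylation of a (Z)-3-iodoalk-2-enoic acid, a known reaction class. The zinc acetylide replaces a copper acetylide with an amine because palladium–copper–amine conditions are known to lactonise such free enynoic acids 5-exo in the coupling flask, which would take the ring closure out of the hands of ZnBr2. ZnBr2 then acts as a hard Lewis acid on the palladium-free acid and the carboxyl oxygen adds to the distal alkyne carbon C6' in the 6-endo-dig mode, protonation of the vinyl–zinc bond giving the pyrone (known ZnBr2-catalysed lactonisation of (Z)-2-en-4-ynoic acids to 2-pyrones). No stereocentre is formed, and C3 and C4 of the butyrolactone are not touched by the weakly basic zinc reagent. The selectivity needed is 6-endo over 5-exo closure: it is secured by the Z geometry fixed in step 7, by removal of palladium before the closure, and by ZnBr2 in place of a soft silver or palladium salt, helped by the vinylogous pull of the carboxyl that makes C6' the electrophilic δ-carbon. The inductive pull of the acetal on C6' is the one factor that could erode this preference.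

Step 9
Reactants: 20 (3R,4R)-3-{[6-(diethoxymethyl)-2-oxo-2H-pyran-4-yl]methyl}-4-(3,4-dimethoxybenzyl)dihydrofuran-2(3H)-one
Product: 21 4-{[(3R,4R)-4-(3,4-dimethoxybenzyl)-2-oxotetrahydrofuran-3-yl]methyl}-2-oxo-2H-pyran-6-carbaldehyde
Conditions: TFA–H2O (4:1), CHCl3, 0 °C → rt
Reagents that add atoms: water, O
Why: Acid-catalysed acetal hydrolysis; both lactone rings and the aryl methyl ethers tolerate aqueous acid, and a strong acid is chosen because the electron-poor pyrone slows ionisation of the acetal.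

Step 10
Reactants: 21 4-{[(3R,4R)-4-(3,4-dimethoxybenzyl)-2-oxotetrahydrofuran-3-yl]methyl}-2-oxo-2H-pyran-6-carbaldehyde
Product: 22 4-{[(3R,4R)-4-(3,4-dimethoxybenzyl)-2-oxotetrahydrofuran-3-yl]methyl}-2-oxo-2H-pyran-6-carboxylic acid
Conditions: NaClO2, NaH2PO4, 2-methylbut-2-ene, t-BuOH–H2O, 0 °C → rt
Reagents that add atoms: sodium chlorite, [Na+].[O-]Cl=O
Why: Pinnick oxidation, in which chlorous acid converts the aldehyde into the acid under buffered conditions that spare both lactones, while 2-methylbut-2-ene traps HOCl before it can chlorinate the dimethoxyarene.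

**Compound list**

1 | 3-(3,4-dimethoxyphenyl)propanoic acid | COc1ccc(CCC(=O)O)cc1OC | starting material
2 | (S)-4-benzyloxazolidin-2-one | O=C1N[C@@H](Cc2ccccc2)CO1 | starting material
3 | 3-(3,4-dimethoxyphenyl)propanoic pivalic anhydride | COc1ccc(CCC(=O)OC(=O)C(C)(C)C)cc1OC | intermediate
4 | (4S)-4-benzyl-3-[3-(3,4-dimethoxyphenyl)propanoyl]oxazolidin-2-one | COc1ccc(CCC(=O)N2C(=O)OC[C@@H]2Cc2ccccc2)cc1OC | intermediate
5 | tert-butyl bromoacetate | CC(C)(C)OC(=O)CBr | starting material
6 | sodium (Z)-enolate of 4 | COc1ccc(C/C=C(\[O-])N2C(=O)OC[C@@H]2Cc2ccccc2)cc1OC.[Na+] | intermediate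
7 | tert-butyl (3R)-3-{[(4S)-4-benzyl-2-oxooxazolidin-3-yl]carbonyl}-4-(3,4-dimethoxyphenyl)butanoate | COc1ccc(C[C@H](CC(=O)OC(C)(C)C)C(=O)N2C(=O)OC[C@@H]2Cc2ccccc2)cc1OC | intermediate
8 | tert-butyl (3R)-4-(3,4-dimethoxyphenyl)-3-(hydroxymethyl)butanoate | COc1ccc(C[C@H](CC(=O)OC(C)(C)C)CO)cc1OC | intermediate
9 | (R)-4-(3,4-dimethoxybenzyl)dihydrofuran-2(3H)-one | COc1ccc(C[C@H]2COC(=O)C2)cc1OC | intermediate
10 | propargyl bromide | C#CCBr | starting material
11 | lithium enolate of 9 | COc1ccc(C[C@H]2COC([O-])=C2)cc1OC.[Li+] | intermediate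
12 | (3R,4R)-4-(3,4-dimethoxybenzyl)-3-(prop-2-yn-1-yl)dihydrofuran-2(3H)-one | COc1ccc(C[C@H]2COC(=O)[C@@H]2CC#C)cc1OC | intermediate
13 | carbon dioxide | O=C=O | starting material
14 | 4-[(3R,4R)-4-(3,4-dimethoxybenzyl)-2-oxotetrahydrofuran-3-yl]but-2-ynoic acid | COc1ccc(C[C@H]2COC(=O)[C@@H]2CC#CC(=O)O)cc1OC | intermediate
15 | (2Z)-4-[(3R,4R)-4-(3,4-dimethoxybenzyl)-2-oxotetrahydrofuran-3-yl]-3-iodobut-2-enoic acid | COc1ccc(C[C@H]2COC(=O)[C@@H]2C/C(I)=C/C(=O)O)cc1OC | intermediate
16 | 3,3-diethoxyprop-1-yne | C#CC(OCC)OCC | starting material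
17 | lithium 3,3-diethoxyprop-1-yn-1-ide | [Li]C#CC(OCC)OCC | intermediate
18 | (3,3-diethoxyprop-1-yn-1-yl)zinc bromide | Br[Zn]C#CC(OCC)OCC | intermediate
19 | (2Z)-3-{[(3R,4R)-4-(3,4-dimethoxybenzyl)-2-oxotetrahydrofuran-3-yl]methyl}-6,6-diethoxyhex-2-en-4-ynoic acid | COc1ccc(C[C@H]2COC(=O)[C@@H]2C/C(C#CC(OCC)OCC)=C/C(=O)O)cc1OC | intermediate
20 | (3R,4R)-3-{[6-(diethoxymethyl)-2-oxo-2H-pyran-4-yl]methyl}-4-(3,4-dimethoxybenzyl)dihydrofuran-2(3H)-one | COc1ccc(C[C@H]2COC(=O)[C@@H]2Cc2cc(C(OCC)OCC)oc(=O)c2)cc1OC | intermediate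
21 | 4-{[(3R,4R)-4-(3,4-dimethoxybenzyl)-2-oxotetrahydrofuran-3-yl]methyl}-2-oxo-2H-pyran-6-carbaldehyde | COc1ccc(C[C@H]2COC(=O)[C@@H]2Cc2cc(C=O)oc(=O)c2)cc1OC | intermediate
22 | 4-{[(3R,4R)-4-(3,4-dimethoxybenzyl)-2-oxotetrahydrofuran-3-yl]methyl}-2-oxo-2H-pyran-6-carboxylic acid | COc1ccc(C[C@H]2COC(=O)[C@@H]2Cc2cc(C(=O)O)oc(=O)c2)cc1OC | target

**Step count**

Total step count: 10. Longest linear sequence: 10 steps (1 → 22).

**Steps most likely to fail**

Risk 1, step 8 (key step). The ring may close in the 5-exo mode, either on residual palladium or because the acetal lowers the electrophilicity of C6'. The coupling may also stall through protonolysis of the zinc acetylide by the free acid. The fallback sets out from 15 and returns at 20, and it moves the ring closure to the ester level. Acid 15 would be methylated with Me3SiCHN2 in MeOH–toluene to methyl (2Z)-4-[(3R,4R)-4-(3,4-dimethoxybenzyl)-2-oxotetrahydrofuran-3-yl]-3-iodobut-2-enoate F1. Sonogashira coupling of this ester with 16 (PdCl2(PPh3)2, CuI, Et3N, THF, rt) should give methyl (2Z)-3-{[(3R,4R)-4-(3,4-dimethoxybenzyl)-2-oxotetrahydrofuran-3-yl]methyl}-6,6-diethoxyhex-2-en-4-ynoate F2, since an ester cannot lactonise under these conditions. Electrophilic iodocyclisation with I2 in CH2Cl2 (chosen over ICl to spare the dimethoxyarene) lets the ester carbonyl oxygen attack the iodonium-activated alkyne 6-endo with loss of the methyl group, giving (3R,4R)-3-{[6-(diethoxymethyl)-5-iodo-2-oxo-2H-pyran-4-yl]methyl}-4-(3,4-dimethoxybenzyl)dihydrofuran-2(3H)-one F3. Reductive deiodination with Pd(OAc)2, PPh3, HCO2H and Et3N in DMF at 60 °C would then deliver 20.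

Risk 2, step 6. Capture of CO2 by the silver acetylide may be incomplete, the ynoic acid may lose CO2 again during work-up, or the base may isomerise the alkyne towards an allene next to the lactone. The fallback sets out from 9 and returns at 14, and it brings in the carboxyl carbon by alkylation in place of CO2 fixation. The lithium enolate 11 would be alkylated, as in step 5, with [(4-bromobut-2-yn-1-yl)oxy](tert-butyl)dimethylsilane to give (3R,4R)-3-[4-(tert-butyldimethylsilyloxy)but-2-yn-1-yl]-4-(3,4-dimethoxybenzyl)dihydrofuran-2(3H)-one F4. Desilylation with Bu4NF buffered with AcOH in THF should give (3R,4R)-4-(3,4-dimethoxybenzyl)-3-(4-hydroxybut-2-yn-1-yl)dihydrofuran-2(3H)-one F5. Jones oxidation of the propargylic alcohol (CrO3, H2SO4, acetone, 0 °C) would give ynoic acid 14.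

Risk 3, step 7. The ynoic acid may lose CO2 on heating before iodide adds, and the Z iodoalkene may isomerise to E on prolonged heating. The fallback sets out from 14 and returns at 20, and it carries out the iodide addition on an ester. Acid 14 would be methylated with Me3SiCHN2 to methyl 4-[(3R,4R)-4-(3,4-dimethoxybenzyl)-2-oxotetrahydrofuran-3-yl]but-2-ynoate F6, which cannot decarboxylate. Treatment with NaI in AcOH, the established conditions for alkyl (Z)-3-iodoalk-2-enoates, should give the methyl (Z)-3-iodoenoate F1. From there the ester path of risk 1 is followed through the methyl enynoate F2 and the 5-iodopyrone F3 to 20.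

**Further compounds**

F1 | step 8 | methyl (2Z)-4-[(3R,4R)-4-(3,4-dimethoxybenzyl)-2-oxotetrahydrofuran-3-yl]-3-iodobut-2-enoate | COc1ccc(C[C@H]2COC(=O)[C@@H]2C/C(I)=C/C(=O)OC)cc1OC
F2 | step 8 | methyl (2Z)-3-{[(3R,4R)-4-(3,4-dimethoxybenzyl)-2-oxotetrahydrofuran-3-yl]methyl}-6,6-diethoxyhex-2-en-4-ynoate | COc1ccc(C[C@H]2COC(=O)[C@@H]2C/C(C#CC(OCC)OCC)=C/C(=O)OC)cc1OC
F3 | step 8 | (3R,4R)-3-{[6-(diethoxymethyl)-5-iodo-2-oxo-2H-pyran-4-yl]methyl}-4-(3,4-dimethoxybenzyl)dihydrofuran-2(3H)-one | COc1ccc(C[C@H]2COC(=O)[C@@H]2Cc2cc(=O)oc(C(OCC)OCC)c2I)cc1OC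
F4 | step 6 | (3R,4R)-3-[4-(tert-butyldimethylsilyloxy)but-2-yn-1-yl]-4-(3,4-dimethoxybenzyl)dihydrofuran-2(3H)-one | COc1ccc(C[C@H]2COC(=O)[C@@H]2CC#CCO[Si](C)(C)C(C)(C)C)cc1OC
F5 | step 6 | (3R,4R)-4-(3,4-dimethoxybenzyl)-3-(4-hydroxybut-2-yn-1-yl)dihydrofuran-2(3H)-one | COc1ccc(C[C@H]2COC(=O)[C@@H]2CC#CCO)cc1OC
F6 | step 7 | methyl 4-[(3R,4R)-4-(3,4-dimethoxybenzyl)-2-oxotetrahydrofuran-3-yl]but-2-ynoate | COc1ccc(C[C@H]2COC(=O)[C@@H]2CC#CC(=O)OC)cc1OC
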